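The dawn run still holds partner at 50.0 h: the two substrates have lost 50.8% of their charge, and its partner charge was 60.0% of theirs, so 15.3% of that partner reads as unspent. Your decision is whether the flask below can stop at 2.5 d.

all flasks: left-handed substrate 0.020 M; right-handed substrate 0.020 M; precatalyst 0.40 mM

| flask | partner | remark | time |
|---|---|---|---|
| midnight | 0.0060 M | run made earlier |  |
| dawn | 0.024 M | run made earlier |  |
| flask | 0.0120 M |  | 2.5 d |

| run | time / h | left-handed substrate / % | right-handed substrate / % | left-handed product / % |
|---|---|---|---|---|
| midnight | 4.00 | 46.6 | 47.8 | 0.9 |
| midnight | 8.00 | 46.8 | 49.0 | 1.9 |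
| midnight | 15.0 | 48.0 | 45.7 | 4.4 |
| midnight | 25.0 | 47.2 | 46.6 | 6.7 |
| midnight | 50.0 | 42.2 | 43.5 | 8.8 |
| dawn | 4.00 | 47.5 | 45.9 | 2.8 |
| dawn | 8.00 | 43.2 | 46.4 | 7.8 |
| dawn | 15.0 | 39.2 | 40.1 | 16.9 |
| dawn | 25.0 | 30.4 | 31.7 | 24.3 |
| dawn | 50.0 | 24.8 | 24.4 | 37.2 |

(each reading ± 1 percentage point)

- free catalyst is single-handed; left-handed substrate and right-handed substrate are mirror images of each other, charged as a racemate, each of them at the stated concentration
- what may be going on: free catalyst + left-handed substrate <-> catalyst intermediate A; left-handed substrate <-> right-handed substrate; partner + catalyst intermediate B -> free catalyst + right-handed product; partner + catalyst intermediate A -> free catalyst + left-handed product; precatalyst -> free catalyst; free catalyst + right-handed substrate <-> catalyst intermediate B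
- an excess is the difference of the two amounts in percent of their sum
- an excess is below zero if the other one leads

- part of the left-handed substrate and right-handed substrate charged together that has reacted at 2.5 d
- excess of left-handed product over right-handed product in the product at 2.5 d
- excess of right-handed substrate over left-handed substrate among what is left of the two at 2.5 d

Take 0.0375 /h from that leftover: it is the mean pseudo-first-order constant of partner loss, ln([partner] charged over [partner] left) divided by the time. On the midnight run it gives 12.7% lost at 50.0 h, and the readings give 14.3%.

Partner is the limiting reagent of the flask, smaller than the substrates at 30.0% of them, so I reckon c as 26.8%. Replacing the curve by its mean costs little: the dawn readings at 25.0 h give 0.0400 /h, which makes c 27.3%, against a scatter of 1 percentage point. The partner unspent at 2.5 d in the flask is reckoned at 3.16% of the substrates, less than c, so I leave recipe and stop time as they stand. From dawn's products I take eP as 46.5%, and eS as zero, its substrates reading 24.8% and 24.4%.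

The forecast gave eS 0.3%, an eP of 42%, lower than mine, and c 27%, this last on the ground that “Both runs fit first-order partner decay”.

The flask gives c 28.1%, eP 45.5% and eS 0.141%, with 9.03% of its partner left against my 10.5%.

    free catalyst + left-handed substrate ⇌ catalyst intermediate A (K = 57.0 /M, k = 1.01 × 10⁵ /M/h)
    left-handed substrate ⇌ right-handed substrate (k = 0.277 /h)
    partner + catalyst intermediate B → free catalyst + right-handed product (k = 41.5 /M/h)
    partner + catalyst intermediate A → free catalyst + left-handed product (k = 545 /M/h)
    precatalyst → free catalyst (k = 0.277 /h)
    free catalyst + right-handed substrate ⇌ catalyst intermediate B (K = 280 /M, k = 7490 /M/h)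

A neighbouring flask is charged with 0.030 M of partner, its other charges and time as in the flask, so its partner stands at 75.0% of the substrates. The same 0.0375 /h reckons its c as 67.1%. That neighbouring flask gives c 67.2%, with 11.4% of its partner left.

(The earlier runs and the new flask are calculated with made-up constants; the scatter is artificial.)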